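Structural features

The target is a 7-oxabicyclo[4.1.0]heptan-2-one: a cyclohexanone (ring carbons C1 to C6, ketone at C1) whose C2–C3 bond is bridged by an oxirane, with a methyl group on C2. C5 carries a chain through C7, the α-carbon of a cross-conjugated dienone (exocyclic methylene C7', ketone C8, (E)-C9=C10, tertiary carbinol C11), and C6 carries an (E)-2-methylbut-2-enoate (tiglate). Four stereocenters sit on the ring as two adjacent pairs, C2/C3 on one side of the carbonyl and C5/C6 on the other; the oxirane oxygen is cis to the C5 chain and the tiglate is trans to it. The fragile groups are the α-methylene ketone (Michael acceptor; deprotonation at C5 would expel the tiglate and lead to a phenol), the α-acyloxy ketone (epimerization at C6, acyl migration), the epoxy ketone (base, reducing metals, strong acid) and the tertiary allylic alcohol (ionization). The carbon skeleton maps onto (R)-carvone, which supplies C5 in the right configuration, so the difficulty is not the skeleton but the oxirane: nucleophilic epoxidation of a carvone-type enone places oxygen anti to the C5 substituent. The key step exploits the fact that C8 lies four bonds from C3 (C3–C4–C5–C7–C8) and must itself end up oxygenated. A C8–O–O unit can reach C3 only across the face that carries the chain, and after the transfer its second oxygen stays on C8.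

Logic of the disconnections

19 to 18: no skeletal bond is cut; the C8 carbonyl is traced back to a C8 carbinol. The cross-conjugated dienone is the most electrophilic part of 19 and is best unveiled last. The gain is that C8–C9 can then come from a carbonyl addition. The forward step needs an oxidant that takes the secondary, doubly allylic alcohol, leaves the tertiary one and is not basic.

18 to 13 and 16: the C8–C9 bond is cut. This splits off the five-carbon end of the chain with its (E)-alkene already fixed and leaves all four stereocenters in 13. The forward step needs an alkenyl metal that adds 1,2 to the aldehyde C8 and ignores the C1 ketone, the ester, the oxirane and a free hydroxyl group.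

16 to 14: the C9–I bond is cut and the alkene is traced back to the alkyne. The forward step must add hydrogen and a metal syn, with the metal on the terminal carbon, so that the (E)-geometry follows.

13 to 12 to 11: no skeletal bond is cut; C8 is lowered to the alcohol and then masked as a silyl ether. The C8 oxygen must be blocked while C6 is functionalized through an enolate. The forward steps need a silyl group that leaves under conditions that spare oxirane and ester, and a non-basic oxidation.

11 to 8 and 9: the acyl C–O bond of the C6 ester is cut. The five-carbon acid is commercial and its (E)-geometry is the stable one. The forward step must acylate a hindered α-ketol without touching the C6–O bond.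

8 to 6: the C6–O bond is cut. C6 is the only enolizable position, so regiochemistry is not an issue. The forward step must deliver oxygen to the enolate face opposite the C5 chain.

6 to 5: the O–Si bond is cut, which returns the free C8 alcohol.

5 to 2: the C3–O and C2–O bonds of the oxirane are cut and that oxygen is reconnected to the C8 oxygen. This removes the ring and two stereocenters and reveals a monocyclic enone one step from 1. The forward step must pass the terminal peroxide oxygen to C3 within the molecule, faster than any intermolecular transfer and faster than base-induced decomposition of the hydroperoxide.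

2 to 1: the C8–O bond is cut with transposition of the alkene. The forward step must oxygenate the terminal carbon of the isopropenyl group and take hydrogen from the methyl group, not from C5.

Other disconnections considered

Alternative 1: The cut is made on both sides of C8, at C7–C8 and C8–C9, so that the dienone is assembled from three pieces: the C7 enol triflate A1 (oxirane, tiglate and a C1 triethylsilyl carbinol in place), carbon monoxide A2 as C8, and the alkenylstannane that is intermediate 15 of the chosen route. Forward, Pd(PPh3)4 would insert into the C7–O bond of A1, take up A2 to give an acylpalladium species and couple it with 15 to give A3; no ring closes and no stereocenter is set.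
- In its favour: the reaction class is well precedented for enol triflates and the medium is neutral. C8 arrives at the ketone level, so neither stoichiometric chromium nor a final oxidation of a doubly allylic alcohol is needed; on these points it is the better plan. It is also better for the oxirane in one respect: a C1 carbinol cis to the chain can direct a metal-catalysed epoxidation to the required face by known chemistry, whereas the chosen relay has no precedent.
- Against it here: A1 can only come from regioselective enolization of an acetyl group at C7. That forces C1 to be reduced and protected beforehand and deprotected and reoxidized afterwards, next to an oxirane and in the presence of the finished dienone. The acetyl group also requires that C7' of 1 is first excised and then rebuilt. Direct coupling without uptake of A2 is a known competitor.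
- Comparison: both plans turn on the C8 oxygen. Here it comes from A2 and serves one purpose; in the chosen plan it comes from O2 together with the oxirane oxygen. The alternative should be longer by about four operations.

Alternative 2: The cut is the ring bond C5–C6, which opens the carbocycle to the acyclic keto aldehyde A4, a 1,2-dicarbonyl compound (C6 aldehyde, C1 ketone) with a (Z)-C2=C3 enone and a trisubstituted C5=C7 alkene carrying the silyloxymethyl group. Forward, a chiral Lewis acid would activate the aldehyde for an intramolecular carbonyl-ene reaction of the citronellal-to-isopulegol kind: C6 bonds to C5, a methyl hydrogen moves to oxygen, C7=C7' appears, and A5 results with C5 and C6 set together.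
- In its favour: the trans relation of the C6 hydroxyl and the C5 chain follows from a chair-like pericyclic transition state, so the C6 oxygen is in place without enolate chemistry. On this point the alternative is the better plan, because the facial question of step 4 disappears. C8 is already oxygenated.
- Against it here: both absolute configurations must come from a catalyst, whereas 1 supplies C5 for nothing. A4 is a hydrating, polymerizable glyoxal whose (Z)-enone geometry is the less stable one, and its C5=C7 geometry decides whether the methyl or the silyloxymethyl group gives up hydrogen. A4 also needs a multistep synthesis of its own.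
- It does not answer the main structural question: the C6 hydroxyl of A5 lies on the face opposite the chain and would steer a directed epoxidation the wrong way, and its C8 oxygen is silylated. The oxirane would still call for the relay of the chosen plan after further steps, or for a reduce, direct and reoxidize detour.
- Comparison: the ene closure is concerted and well understood, a point in its favour over the stepwise, unprecedented relay. In step economy it should be clearly longer.

Alternative 3: The cut removes C2 with its methyl group from the ring (bonds C1–C2 and C2–C3), leaving the cyclopentanone A6 that already carries the C6 silyl ether and the C5 chain as a p-methoxybenzyl ether. Forward, Sc(OTf)3 would activate the ketone for addition of diazoethane A7; loss of N2 with 1,2-shift of C3 would insert C2 and give the 2-methylcyclohexanone A8.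
- In its favour: a trans-2-oxy-3-alkenylcyclopentanone such as A6 is the usual outcome of conjugate addition to a cyclopentenone followed by enolate oxidation, so C5 and C6 would be set early by reliable substrate control, equal to or better than step 4 of the chosen plan. The homologation is catalytic, and singlet oxygen and a free hydroperoxide are avoided.
- Against it here: the shift must be made by the C3 methylene and not by the oxygen-bearing C6, which is electronically reasonable but has to be earned. A7 is not commercial and must be generated from a nitroso precursor and handled as an explosive, toxic gas, a hazard at least equal to that of the hydroperoxide. A8 is saturated, so the C2=C3 double bond must be introduced by a dehydrogenation that chooses C2 over C6, and the oxirane still has to be placed on the chain face, the very problem the chosen plan solves.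
- Comparison: the alternative rebuilds a methyl-substituted cyclohexenone that 1 already contains. Mechanistically it is on firm ground (known catalysis against an unprecedented relay), which is to its credit. In step economy it should be the longest of the four plans.

Key step: step 2

Assumptions (remarks on the chemistry):
- Ring locants C1 to C6 and chain locants C7 to C11 are used as defined above.
- A check of all stereodescriptors shows that (R)-carvone carries the C5 configuration of the target and that the target is (1S,3S,4S,6S) in bicyclic numbering, so no structure needed correction.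
- The precursor of the key step is kept as hydroperoxide 2 but enters the reaction as its preformed potassium salt 3.
- Alcohol 18 is carried as a mixture of C8 epimers.

Step 1
Reactants: 1 (R)-carvone
Product: 2 (5R)-5-(3-hydroperoxyprop-1-en-2-yl)-2-methylcyclohex-2-en-1-one
Conditions: O2 (1 atm), tetraphenylporphyrin (0.5 mol%), CH2Cl2, white LED through a 450 nm long-pass filter, 0 °C
Reagents that add atoms: dioxygen, O=O
Why: Schenck ene reaction: singlet oxygen attacks only the electron-rich 1,1-disubstituted alkene (the enone alkene is inert), bonds to the terminal carbon and takes hydrogen from the freely rotating methyl group, not from C5–H, which lies in the alkene plane; C5 is untouched and no new stereocenter forms. Long-wavelength light excites the sensitizer only and spares the enone chromophore.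

Step 2
Reactants: 2 (5R)-5-(3-hydroperoxyprop-1-en-2-yl)-2-methylcyclohex-2-en-1-one
Product: 5 (1S,4R,6S)-4-(3-hydroxyprop-1-en-2-yl)-1-methyl-7-oxabicyclo[4.1.0]heptan-2-one (oxirane cis to the C5 chain), via potassium peroxide 3 (not isolated), via bridged peroxy enolate 4 (not isolated)
Conditions: KOt-Bu (1.0 equiv), THF (0.005 M), −78 °C to 0 °C; then aq. NH4Cl
Reagents that add atoms: none
Why: Proposed new method: the reasoning is that the potassium peroxide 3, with the C5 chain axial, reaches C3 only across the chain face (7-exo-trig conjugate addition through a seven-membered transition state) to give the bridged peroxy enolate 4, whose C2 carbon then displaces the C8 alkoxide by substitution at the C3-bound oxygen, the tether holding the leaving oxygen on the far side of C3 from C2; the closest known reaction types are the Weitz–Scheffer epoxidation of enones with alkyl hydroperoxide anions and intramolecular peroxy-Michael additions that stop at bridged cyclic peroxides. The oxirane closes in a 3-exo-tet mode at oxygen, in the same event that opens the seven-membered peroxide bridge. C3 is set by the tether, because the C5 stereocenter of (R)-carvone holds the peroxide on one face only, and C2 follows because an oxirane on a six-membered ring must be cis-fused. Addition of the peroxide to the C1 carbonyl is also within reach but is reversible and cannot collapse further, so it should only delay the reaction. Full deprotonation with one equivalent of KOt-Bu at low temperature leaves no neutral hydroperoxide for base-induced dehydration to the enal (Kornblum–DeLaMare), and high dilution keeps bimolecular oxygen transfer, which would give the trans-epoxide, slow relative to the unimolecular relay. No atom is added: one oxygen of the hydroperoxide becomes the oxirane oxygen and the other stays on C8.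

Step 3
Reactants: 5 (1S,4R,6S)-4-(3-hydroxyprop-1-en-2-yl)-1-methyl-7-oxabicyclo[4.1.0]heptan-2-one
Product: 6 (1S,4R,6S)-1-methyl-4-[3-(triethylsilyloxy)prop-1-en-2-yl]-7-oxabicyclo[4.1.0]heptan-2-one
Conditions: TESCl, imidazole, CH2Cl2, 0 °C to rt
Reagents that add atoms: triethylsilyl chloride, CC[Si](Cl)(CC)CC
Why: Imidazole-assisted silylation of a primary alcohol; the triethylsilyl ether masks the C8 hydroxyl during the enolate step and can later be removed under acid mild enough to spare oxirane and ester.

Step 4
Reactants: 6 (1S,4R,6S)-1-methyl-4-[3-(triethylsilyloxy)prop-1-en-2-yl]-7-oxabicyclo[4.1.0]heptan-2-one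
Product: 8 (1S,3S,4S,6S)-3-hydroxy-1-methyl-4-[3-(triethylsilyloxy)prop-1-en-2-yl]-7-oxabicyclo[4.1.0]heptan-2-one (C6 hydroxyl trans to the C5 chain), via sodium enolate 7 (not isolated)
Conditions: NaN(SiMe3)2 (1.1 equiv), THF, −78 °C; then 2-(phenylsulfonyl)-3-phenyloxaziridine, −78 °C; then aq. NH4Cl
Reagents that add atoms: 2-(phenylsulfonyl)-3-phenyloxaziridine (Davis oxaziridine), O=S(=O)(c1ccccc1)N1OC1c1ccccc1
Why: Enolate α-hydroxylation with a Davis oxaziridine: C6 is the only enolizable position (C2 is quaternary), and oxygen should be transferred to the enolate face opposite the adjacent C5 chain and the oxirane oxygen, as in alkylations and hydroxylations of carvone enolates, which sets C6 trans to the chain (also the diequatorial arrangement). The sodium counter-ion limits addition of the enolate to the sulfonimine by-product.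

Step 5
Reactants: 8 (1S,3S,4S,6S)-3-hydroxy-1-methyl-4-[3-(triethylsilyloxy)prop-1-en-2-yl]-7-oxabicyclo[4.1.0]heptan-2-one; 9 tiglic acid
Product: 11 (1S,3S,4S,6S)-1-methyl-2-oxo-4-[3-(triethylsilyloxy)prop-1-en-2-yl]-7-oxabicyclo[4.1.0]heptan-3-yl (2E)-2-methylbut-2-enoate, via mixed anhydride 10 (not isolated)
Conditions: 9, 2,4,6-trichlorobenzoyl chloride, Et3N, toluene, rt; then 8, DMAP (0.2 equiv), toluene, rt
Reagents that add atoms: none
Why: Yamaguchi esterification: the mixed anhydride 10 transfers the less hindered tigloyl group through its acylpyridinium ion to the hindered α-ketol; the C6–O bond is not broken, so the configuration is retained, and the (E)-geometry of the tiglate is the stable one.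

Step 6
Reactants: 11 (1S,3S,4S,6S)-1-methyl-2-oxo-4-[3-(triethylsilyloxy)prop-1-en-2-yl]-7-oxabicyclo[4.1.0]heptan-3-yl (2E)-2-methylbut-2-enoate
Product: 12 (1S,3S,4S,6S)-4-(3-hydroxyprop-1-en-2-yl)-1-methyl-2-oxo-7-oxabicyclo[4.1.0]heptan-3-yl (2E)-2-methylbut-2-enoate
Conditions: PPTS (0.1 equiv), MeOH, 0 °C
Reagents that add atoms: none
Why: Acid-catalysed methanolysis of a primary triethylsilyl ether; the conditions should be too mild to open the carbonyl-deactivated oxirane or to transesterify the tiglate, and 12 is taken on at once to forestall acyl migration.

Step 7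
Reactants: 12 (1S,3S,4S,6S)-4-(3-hydroxyprop-1-en-2-yl)-1-methyl-2-oxo-7-oxabicyclo[4.1.0]heptan-3-yl (2E)-2-methylbut-2-enoate
Product: 13 (1S,3S,4S,6S)-1-methyl-2-oxo-4-(3-oxoprop-1-en-2-yl)-7-oxabicyclo[4.1.0]heptan-3-yl (2E)-2-methylbut-2-enoate
Conditions: Dess–Martin periodinane, NaHCO3, CH2Cl2, 0 °C to rt
Reagents that add atoms: none
Why: Dess–Martin oxidation of the primary allylic alcohol to the 2-substituted acrolein under buffered, non-basic conditions, which avoids deprotonation at C5 and over-oxidation.

Step 8
Reactants: 14 2-methylbut-3-yn-2-ol
Product: 16 (3E)-4-iodo-2-methylbut-3-en-2-ol, via vinylstannane 15 (not isolated)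
Conditions: Bu3SnH, PdCl2(PPh3)2 (1 mol%), THF, 0 °C to rt; then I2, 0 °C
Reagents that add atoms: iodine, II
Why: Palladium-catalysed syn-hydrostannylation places tin on the terminal carbon, away from the bulky tertiary carbinol, to give the (E)-alkenylstannane 15; iododestannylation then proceeds with retention of the alkene geometry.

Step 9
Reactants: 13 (1S,3S,4S,6S)-1-methyl-2-oxo-4-(3-oxoprop-1-en-2-yl)-7-oxabicyclo[4.1.0]heptan-3-yl (2E)-2-methylbut-2-enoate; 16 (3E)-4-iodo-2-methylbut-3-en-2-ol
Product: 18 (1S,3S,4S,6S)-4-[(4E)-3,6-dihydroxy-6-methylhepta-1,4-dien-2-yl]-1-methyl-2-oxo-7-oxabicyclo[4.1.0]heptan-3-yl (2E)-2-methylbut-2-enoate (both C8 epimers), via alkenylchromium reagent 17 (not isolated)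
Conditions: CrCl2 (4 equiv), NiCl2 (1 mol%), degassed DMSO, rt
Reagents that add atoms: none
Why: Nozaki–Hiyama–Kishi reaction: zerovalent nickel inserts into the C–I bond, the alkenyl group passes to trivalent chromium, and the alkenylchromium reagent 17 adds 1,2 to the aldehyde only, leaving ketone, ester and free hydroxyl groups untouched. The new C8 stereocenter is not controlled and need not be, since it is oxidized in the next step.

Step 10
Reactants: 18 (1S,3S,4S,6S)-4-[(4E)-3,6-dihydroxy-6-methylhepta-1,4-dien-2-yl]-1-methyl-2-oxo-7-oxabicyclo[4.1.0]heptan-3-yl (2E)-2-methylbut-2-enoate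
Product: 19 (1S,3S,4S,6S)-4-[(4E)-6-hydroxy-6-methyl-3-oxohepta-1,4-dien-2-yl]-1-methyl-2-oxo-7-oxabicyclo[4.1.0]heptan-3-yl (2E)-2-methylbut-2-enoate (CNP0263368.1)
Conditions: Dess–Martin periodinane, NaHCO3, CH2Cl2, 0 °C
Reagents that add atoms: none
Why: Dess–Martin oxidation of the secondary, doubly allylic alcohol; the tertiary carbinol cannot be oxidized, and the buffered, non-basic medium protects the α-methylene ketone, the oxirane and the C6 ester.

Compound list

1 | (R)-carvone, (5R)-2-methyl-5-(prop-1-en-2-yl)cyclohex-2-en-1-one | CC(=C)[C@@H]1CC=C(C)C(=O)C1 | starting material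
2 | (5R)-5-(3-hydroperoxyprop-1-en-2-yl)-2-methylcyclohex-2-en-1-one | C=C(COO)[C@@H]1CC=C(C)C(=O)C1 | intermediate
3 | potassium 2-[(1R)-4-methyl-5-oxocyclohex-3-en-1-yl]prop-2-en-1-yl peroxide (potassium salt of 2) | C=C(CO[O-])[C@@H]1CC=C(C)C(=O)C1.[K+] | intermediate (not isolated)
4 | potassium 9-methyl-5-methylidene-2,3-dioxabicyclo[4.3.1]dec-8-en-8-olate (peroxide bridge from C3 to C8 on the face of the C5 chain; configuration derived from 2) | C=C1COO[C@H]2C[C@@H]1CC([O-])=C2C.[K+] | intermediate (not isolated)
5 | (1S,4R,6S)-4-(3-hydroxyprop-1-en-2-yl)-1-methyl-7-oxabicyclo[4.1.0]heptan-2-one (oxirane cis to the chain) | C=C(CO)[C@@H]1C[C@@H]2O[C@]2(C)C(=O)C1 | intermediate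
6 | (1S,4R,6S)-1-methyl-4-[3-(triethylsilyloxy)prop-1-en-2-yl]-7-oxabicyclo[4.1.0]heptan-2-one | C=C(CO[Si](CC)(CC)CC)[C@@H]1C[C@@H]2O[C@]2(C)C(=O)C1 | intermediate
7 | sodium enolate of 6 (C1–C6 enolate) | C=C(CO[Si](CC)(CC)CC)[C@@H]1C[C@@H]2O[C@]2(C)C([O-])=C1.[Na+] | intermediate (not isolated)
8 | (1S,3S,4S,6S)-3-hydroxy-1-methyl-4-[3-(triethylsilyloxy)prop-1-en-2-yl]-7-oxabicyclo[4.1.0]heptan-2-one | C=C(CO[Si](CC)(CC)CC)[C@@H]1C[C@@H]2O[C@]2(C)C(=O)[C@H]1O | intermediate
9 | tiglic acid, (2E)-2-methylbut-2-enoic acid | C/C=C(\C)C(=O)O | starting material
10 | (2E)-2-methylbut-2-enoic 2,4,6-trichlorobenzoic anhydride | C/C=C(\C)C(=O)OC(=O)c1c(Cl)cc(Cl)cc1Cl | intermediate (not isolated)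
11 | (1S,3S,4S,6S)-1-methyl-2-oxo-4-[3-(triethylsilyloxy)prop-1-en-2-yl]-7-oxabicyclo[4.1.0]heptan-3-yl (2E)-2-methylbut-2-enoate | C=C(CO[Si](CC)(CC)CC)[C@@H]1C[C@@H]2O[C@]2(C)C(=O)[C@H]1OC(=O)/C(C)=C/C | intermediate
12 | (1S,3S,4S,6S)-4-(3-hydroxyprop-1-en-2-yl)-1-methyl-2-oxo-7-oxabicyclo[4.1.0]heptan-3-yl (2E)-2-methylbut-2-enoate | C=C(CO)[C@@H]1C[C@@H]2O[C@]2(C)C(=O)[C@H]1OC(=O)/C(C)=C/C | intermediate
13 | (1S,3S,4S,6S)-1-methyl-2-oxo-4-(3-oxoprop-1-en-2-yl)-7-oxabicyclo[4.1.0]heptan-3-yl (2E)-2-methylbut-2-enoate | C=C(C=O)[C@@H]1C[C@@H]2O[C@]2(C)C(=O)[C@H]1OC(=O)/C(C)=C/C | intermediate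
14 | 2-methylbut-3-yn-2-ol | CC(C)(O)C#C | starting material
15 | (3E)-2-methyl-4-(tributylstannyl)but-3-en-2-ol | CC(C)(O)/C=C/[Sn](CCCC)(CCCC)CCCC | intermediate (not isolated)
16 | (3E)-4-iodo-2-methylbut-3-en-2-ol | CC(C)(O)/C=C/I | intermediate
17 | [(1E)-3-hydroxy-3-methylbut-1-en-1-yl]chromium dichloride (solvent ligands omitted) | CC(C)(O)/C=C/[Cr](Cl)Cl | intermediate (not isolated)
18 | (1S,3S,4S,6S)-4-[(4E)-3,6-dihydroxy-6-methylhepta-1,4-dien-2-yl]-1-methyl-2-oxo-7-oxabicyclo[4.1.0]heptan-3-yl (2E)-2-methylbut-2-enoate, both C8 epimers | C=C(C(O)/C=C/C(C)(C)O)[C@@H]1C[C@@H]2O[C@]2(C)C(=O)[C@H]1OC(=O)/C(C)=C/C | intermediate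
19 | (1S,3S,4S,6S)-4-[(4E)-6-hydroxy-6-methyl-3-oxohepta-1,4-dien-2-yl]-1-methyl-2-oxo-7-oxabicyclo[4.1.0]heptan-3-yl (2E)-2-methylbut-2-enoate | C=C(C(=O)/C=C/C(C)(C)O)[C@@H]1C[C@@H]2O[C@]2(C)C(=O)[C@H]1OC(=O)/C(C)=C/C | target

Total step count: 10. Longest linear sequence: 9 steps from 1 (steps 1 to 7, 9 and 10); step 8 is the one-step side branch.

Steps least certain to work

Step 2 (the key step, a proposed new method). The unimolecular oxygen relay may be outpaced. The competitors are loss of water from the primary hydroperoxide to the enal wherever neutral hydroperoxide meets base, intermolecular oxygen transfer to the unhindered face, and unproductive parking of the peroxide on the C1 carbonyl. The relay is vulnerable because it needs the less populated conformer with the C5 chain axial and a constrained displacement at oxygen. The fallback uses known chemistry only, sets out from 2 and returns to the route at 6. The hydroperoxide is reduced with PPh3 to (5R)-5-(3-hydroxyprop-1-en-2-yl)-2-methylcyclohex-2-en-1-one F1, which is silylated (TESCl, imidazole) to its triethylsilyl ether F2. Luche reduction (NaBH4, CeCl3·7H2O, MeOH, −78 °C) should give the (1R,5R)-cis-allylic alcohol F3, with the hydroxyl cis to the C5 chain. Hydroxyl-directed epoxidation (VO(acac)2, t-BuOOH, CH2Cl2) should place the oxirane syn to that hydroxyl and hence cis to the chain in the all-cis epoxy alcohol F4, and Dess–Martin oxidation gives 6. This costs four more steps and puts neither oxygen of O2 into the oxirane, but the face is set by precedented directing effects.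

Step 1. The ene reaction of a 1,1-disubstituted alkene is slow, so long irradiation may let sensitizer bleaching, enone photochemistry (intramolecular [2+2] cycloaddition) and abstraction of the C5 hydrogen compete. The fallback sets out from 1 and returns at 2. Ene-type allylic chlorination (Ca(OCl)2, CO2, CH2Cl2/H2O) gives (5R)-5-(3-chloroprop-1-en-2-yl)-2-methylcyclohex-2-en-1-one F5, Finkelstein exchange (NaI, acetone) gives (5R)-5-(3-iodoprop-1-en-2-yl)-2-methylcyclohex-2-en-1-one F6, and silver-assisted perhydrolysis (AgOCOCF3, H2O2 in Et2O, 0 °C) gives 2. The medium stays non-basic, so the enone is not epoxidized, and the 2-substituted allyl unit is symmetrical, so direct and allylic substitution lead to the same product.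

Step 4. Oxygen transfer to the rather flat epoxy enolate may show insufficient facial selectivity, or the enolate may add to the sulfonimine by-product. The fallback sets out from 6 and returns at 11. If transfer occurs mainly on the chain face, the product is the C6 epimer (1S,3R,4S,6S)-3-hydroxy-1-methyl-4-[3-(triethylsilyloxy)prop-1-en-2-yl]-7-oxabicyclo[4.1.0]heptan-2-one F7. It would be esterified with 9 under Mitsunobu conditions (PPh3, DIAD, toluene, 0 °C), which invert C6, so that both epimers converge on 11.

Step 9. Electron transfer from divalent chromium to the α,β-epoxy ketone or the α-acyloxy ketone (reductive opening of the oxirane, loss of the ester) may compete with the nickel-mediated formation of 17 and its addition to the aldehyde. The fallback sets out from 13 and returns at 19, so it also replaces step 10. Pinnick oxidation (NaClO2, NaH2PO4, 2-methylbut-2-ene, t-BuOH/H2O) gives 2-[(1S,3S,4S,6S)-1-methyl-2-oxo-3-{[(2E)-2-methylbut-2-enoyl]oxy}-7-oxabicyclo[4.1.0]heptan-4-yl]prop-2-enoic acid F8. The acid is converted under neutral conditions with 1-chloro-N,N,2-trimethylprop-1-en-1-amine into the acid chloride F9. A Stille acylation (Pd2(dba)3, tri(2-furyl)phosphine, THF, rt) with stannane 15, isolated before the iodination of step 8, should then give 19 directly at the ketone oxidation state, without chromium.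

Further compounds

F1 | step 2 | (5R)-5-(3-hydroxyprop-1-en-2-yl)-2-methylcyclohex-2-en-1-one | C=C(CO)[C@@H]1CC=C(C)C(=O)C1
F2 | step 2 | (5R)-2-methyl-5-[3-(triethylsilyloxy)prop-1-en-2-yl]cyclohex-2-en-1-one | C=C(CO[Si](CC)(CC)CC)[C@@H]1CC=C(C)C(=O)C1
F3 | step 2 | (1R,5R)-2-methyl-5-[3-(triethylsilyloxy)prop-1-en-2-yl]cyclohex-2-en-1-ol (hydroxyl cis to the chain) | C=C(CO[Si](CC)(CC)CC)[C@@H]1CC=C(C)[C@H](O)C1
F4 | step 2 | 1-methyl-4-[3-(triethylsilyloxy)prop-1-en-2-yl]-7-oxabicyclo[4.1.0]heptan-2-ol with hydroxyl, oxirane and chain on one face | C=C(CO[Si](CC)(CC)CC)[C@@H]1C[C@@H]2O[C@]2(C)[C@H](O)C1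
F5 | step 1 | (5R)-5-(3-chloroprop-1-en-2-yl)-2-methylcyclohex-2-en-1-one | C=C(CCl)[C@@H]1CC=C(C)C(=O)C1
F6 | step 1 | (5R)-5-(3-iodoprop-1-en-2-yl)-2-methylcyclohex-2-en-1-one | C=C(CI)[C@@H]1CC=C(C)C(=O)C1
F7 | step 4 | (1S,3R,4S,6S)-3-hydroxy-1-methyl-4-[3-(triethylsilyloxy)prop-1-en-2-yl]-7-oxabicyclo[4.1.0]heptan-2-one (C6 epimer of 8) | C=C(CO[Si](CC)(CC)CC)[C@@H]1C[C@@H]2O[C@]2(C)C(=O)[C@@H]1O
F8 | step 9 | 2-[(1S,3S,4S,6S)-1-methyl-2-oxo-3-{[(2E)-2-methylbut-2-enoyl]oxy}-7-oxabicyclo[4.1.0]heptan-4-yl]prop-2-enoic acid | C=C(C(=O)O)[C@@H]1C[C@@H]2O[C@]2(C)C(=O)[C@H]1OC(=O)/C(C)=C/C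
F9 | step 9 | acid chloride of F8 | C=C(C(=O)Cl)[C@@H]1C[C@@H]2O[C@]2(C)C(=O)[C@H]1OC(=O)/C(C)=C/C
A1 | alternative 1 | C7 enol triflate with C1 triethylsilyl carbinol, oxirane and C6 tiglate | C=C(OS(=O)(=O)C(F)(F)F)[C@@H]1C[C@@H]2O[C@]2(C)[C@H](O[Si](CC)(CC)CC)[C@H]1OC(=O)/C(C)=C/C
A2 | alternative 1 | carbon monoxide | [C-]#[O+]
A3 | alternative 1 | C1-O-triethylsilyl carbinol of the target with the complete dienone side chain | C=C(C(=O)/C=C/C(C)(C)O)[C@@H]1C[C@@H]2O[C@]2(C)[C@H](O[Si](CC)(CC)CC)[C@H]1OC(=O)/C(C)=C/C
A4 | alternative 2 | (3Z,6Z)-8-(tert-butyldimethylsilyloxy)-3,7-dimethyl-2-oxoocta-3,6-dienal | O=CC(=O)/C(C)=C\C/C=C(/C)CO[Si](C)(C)C(C)(C)C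
A5 | alternative 2 | trans-6-hydroxy-2-methyl-5-[3-(tert-butyldimethylsilyloxy)prop-1-en-2-yl]cyclohex-2-enone | C=C(CO[Si](C)(C)C(C)(C)C)[C@@H]1CC=C(C)C(=O)[C@H]1O
A6 | alternative 3 | trans-2-(tert-butyldimethylsilyloxy)-3-[3-(4-methoxybenzyloxy)prop-1-en-2-yl]cyclopentanone | C=C(COCc1ccc(OC)cc1)[C@@H]2CCC(=O)[C@H]2O[Si](C)(C)C(C)(C)C
A7 | alternative 3 | diazoethane | CC=[N+]=[N-]
A8 | alternative 3 | ring-expanded 2-methylcyclohexanone with C5 chain as p-methoxybenzyl ether and C6 silyl ether | C=C(COCc1ccc(OC)cc1)[C@@H]2CC[C@@H](C)C(=O)[C@H]2O[Si](C)(C)C(C)(C)C
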